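The route rests on cutting ring A at C2–C3 (labdane numbering). The key step is a one-pot Michael–Dieckmann annulation: the regiodefined C10 enolate of a 3-substituted 2-methylcyclohexanone adds to tert-butyl acrylate (C10–C1) and the new C2 ester enolate acylates the C3 ester. It closes ring A, sets quaternary C10 and the trans ring fusion, and installs O3. It exploits the C3 carbinol of ring A lying between the non-enolisable gem-dimethyl carbon C4 and the C1–C2 ethano bridge to the ring-fusion carbon C10. The precursor is the silyl enol ether from an enantioselective Mukaiyama–Michael addition of a dimethylketene acetal to 2-methylcyclohexenone.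

Key step: step 2

Remark: positions are given in labdane numbering (decalin C1–C10, C17 on C8, side chain C11–C16).
Remark: the enantiomer of the prolinol-derived oxazaborolidinium ion that gives the (S)-configured adduct is used in step 1.
Remark: lactone 14 is taken as a commercial compound.

Step 1
Reactants: 1 2-methylcyclohex-2-en-1-one; 2 1-methoxy-2-methyl-1-(trimethylsilyloxy)prop-1-ene
Product: 3 methyl 2-methyl-2-[(1S)-2-methyl-3-(trimethylsilyloxy)cyclohex-2-en-1-yl]propanoate
Conditions: diphenylprolinol-derived B-(o-tolyl)oxazaborolidine·HNTf2 (10 mol %, antipode giving the (1S) adduct), Ph3PO (25 mol %), toluene, −20 °C; Et3N quench, non-aqueous work-up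
Reagents that add atoms: none
Why: Mukaiyama–Michael addition in which the chiral oxazaborolidinium ion binds the enone carbonyl and shields one face of C5, so the ketene acetal should add to the other face and set C5, while silyl transfer to oxygen leaves the regiodefined C9–O–Si/C10 enol ether.

Step 2
Reactants: 3 methyl 2-methyl-2-[(1S)-2-methyl-3-(trimethylsilyloxy)cyclohex-2-en-1-yl]propanoate; 4 tert-butyl acrylate
Product: 7 tert-butyl (4aR,8aR)-4,4,8a-trimethyl-3,8-dioxodecahydronaphthalene-2-carboxylate, via potassium enolate 5 (not isolated), via Michael adduct 6 (not isolated)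
Conditions: KOt-Bu (1.0 equiv), THF, 0 °C; tert-butyl acrylate (1.05 equiv), −78 °C → rt; AcOH quench
Reagents that add atoms: none
Why: KOt-Bu cleaves the Si–O bond of 3 to the regiodefined tetrasubstituted enolate 5, which adds through C10 to the acrylate (Michael addition, C10–C1), and the resulting tert-butyl ester enolate at C2 attacks the C3 methyl ester (Dieckmann condensation, C2–C3) with loss of methoxide, which deprotonates the β-keto ester and makes the sequence irreversible. The closest known reaction type is the Michael–Dieckmann (Michael–Claisen) annulation of ketone enolates with acrylates. Ring A closes in a 6-(enolexo)-exo-trig mode. C10 is set by approach of the acrylate anti to the bulky pseudoaxial C5 substituent, which places the C1 and C4 arms trans and so gives the trans-decalin; the C2 centre is of no consequence because its carboxyl group is removed in step 4. The step needs reaction at C10 and not at C8, which the enol ether regiochemistry of 3 secures, and acylation by C2 only, which is secured because C4 is quaternary and because the alternative Claisen closure from C8 would give a bridgehead, non-enolisable β-diketone that reverts.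

Step 3
Reactants: 7 tert-butyl (4aR,8aR)-4,4,8a-trimethyl-3,8-dioxodecahydronaphthalene-2-carboxylate
Product: 9 tert-butyl (4aS,8aR)-4,4,8a-trimethyl-3-oxo-8-(trifluoromethylsulfonyloxy)-1,2,3,4,4a,5,6,8a-octahydronaphthalene-2-carboxylate, via dipotassium dienolate 8 (not isolated)
Conditions: KN(SiMe3)2 (2.2 equiv), THF, −78 °C; PhNTf2 (1.05 equiv), −78 → 0 °C; aq. HCl work-up
Reagents that add atoms: N-phenyl-bis(trifluoromethanesulfonimide) O=S(=O)(N(c1ccccc1)S(=O)(=O)C(F)(F)F)C(F)(F)F
Why: Enol triflate formation in which the unstabilised C9 ketone enolate oxygen of dienolate 8 should be sulfonylated much faster than the stabilised β-keto ester enolate, C8 being the only enolisable position of the C9 ketone because C10 is quaternary.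

Step 4
Reactants: 9 tert-butyl (4aS,8aR)-4,4,8a-trimethyl-3-oxo-8-(trifluoromethylsulfonyloxy)-1,2,3,4,4a,5,6,8a-octahydronaphthalene-2-carboxylate
Product: 11 (4aS,8aR)-5,5,8a-trimethyl-6-oxo-3,4,4a,5,6,7,8,8a-octahydronaphthalen-1-yl trifluoromethanesulfonate, via β-keto acid 10 (not isolated)
Conditions: TFA, CH2Cl2, rt; then toluene, 90 °C
Reagents that add atoms: none
Why: Acidolysis of the tert-butyl ester and thermal decarboxylation of the β-keto acid remove the activating carboxyl group from C2, and the vinyl triflate is inert to acid.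

Step 5
Reactants: 11 (4aS,8aR)-5,5,8a-trimethyl-6-oxo-3,4,4a,5,6,7,8,8a-octahydronaphthalen-1-yl trifluoromethanesulfonate
Product: 12 (4aR,6R,8aR)-6-hydroxy-5,5,8a-trimethyl-3,4,4a,5,6,7,8,8a-octahydronaphthalen-1-yl trifluoromethanesulfonate
Conditions: NaBH4, MeOH/CH2Cl2, 0 °C
Reagents that add atoms: none
Why: Borohydride reduction in which hydride should attack the C3 carbonyl along the axial trajectory, on the face away from the C10 methyl and the axial C4 methyl, to give the equatorial (3R) alcohol, while the vinyl triflate is untouched.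

Step 6
Reactants: 12 (4aR,6R,8aR)-6-hydroxy-5,5,8a-trimethyl-3,4,4a,5,6,7,8,8a-octahydronaphthalen-1-yl trifluoromethanesulfonate
Product: 13 (4aR,6R,8aR)-6-[tert-butyl(dimethyl)silyl]oxy-5,5,8a-trimethyl-3,4,4a,5,6,7,8,8a-octahydronaphthalen-1-yl trifluoromethanesulfonate
Conditions: TBSOTf, 2,6-lutidine, CH2Cl2, 0 °C
Reagents that add atoms: tert-butyldimethylsilyl trifluoromethanesulfonate CC(C)(C)[Si](C)(C)OS(=O)(=O)C(F)(F)F
Why: Silylation of the hindered secondary alcohol with the reactive silyl triflate protects O3 against the later oxidation at C8.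

Step 7
Reactants: 14 4-methyl-5,6-dihydro-2H-pyran-2-one
Product: 15 methyl (2Z)-5-iodo-3-methylpent-2-enoate
Conditions: Me3SiI, CH2Cl2, rt; then MeOH, 40 °C
Reagents that add atoms: iodotrimethylsilane C[Si](C)(C)I; methanol CO
Why: Lactone cleavage by iodotrimethylsilane (iodide attacks the O–CH2 carbon) and acid-promoted methanolysis of the silyl ester should give the iodo ester, the Z geometry being carried over from the ring.

Step 8
Reactants: 13 (4aR,6R,8aR)-6-[tert-butyl(dimethyl)silyl]oxy-5,5,8a-trimethyl-3,4,4a,5,6,7,8,8a-octahydronaphthalen-1-yl trifluoromethanesulfonate; 15 methyl (2Z)-5-iodo-3-methylpent-2-enoate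
Product: 17 methyl (2Z)-5-[(4aS,6R,8aR)-6-[tert-butyl(dimethyl)silyl]oxy-5,5,8a-trimethyl-3,4,4a,5,6,7,8,8a-octahydronaphthalen-1-yl]-3-methylpent-2-enoate, via alkylzinc iodide 16 (not isolated)
Conditions: Zn dust (Me3SiCl/BrCH2CH2Br activated), THF, 40 °C; then 13, PdCl2(dppf) (5 mol %), LiCl, THF/NMP, 60 °C
Reagents that add atoms: none
Why: Negishi coupling in which zinc inserts into the primary C–I bond and the alkylzinc iodide couples with the enol triflate under palladium catalysis with retention of both alkene geometries, ester and silyl ether being tolerated.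

Step 9
Reactants: 17 methyl (2Z)-5-[(4aS,6R,8aR)-6-[tert-butyl(dimethyl)silyl]oxy-5,5,8a-trimethyl-3,4,4a,5,6,7,8,8a-octahydronaphthalen-1-yl]-3-methylpent-2-enoate
Product: 19 methyl (2Z)-5-[(1S,2S,4aS,6R,8aR)-6-[tert-butyl(dimethyl)silyl]oxy-2-hydroxy-5,5,8a-trimethyldecahydronaphthalen-1-yl]-3-methylpent-2-enoate, via alkylborane 18 (not isolated)
Conditions: BH3·THF, THF, 0 °C → rt; then H2O2, aq. NaOAc, 0 °C → rt
Reagents that add atoms: hydrogen peroxide OO
Why: Hydroboration–oxidation in which borane should add syn to the electron-rich C8=C9 bond from the face opposite the axial C10 methyl with boron at the less substituted C8, so that H9 enters anti to the methyl and the side chain becomes equatorial, while the electron-poor enoate reacts far more slowly.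

Step 10
Reactants: 19 methyl (2Z)-5-[(1S,2S,4aS,6R,8aR)-6-[tert-butyl(dimethyl)silyl]oxy-2-hydroxy-5,5,8a-trimethyldecahydronaphthalen-1-yl]-3-methylpent-2-enoate
Product: 20 methyl (2Z)-5-[(1S,4aS,6R,8aR)-6-[tert-butyl(dimethyl)silyl]oxy-5,5,8a-trimethyl-2-oxodecahydronaphthalen-1-yl]-3-methylpent-2-enoate
Conditions: Dess–Martin periodinane, CH2Cl2, rt
Reagents that add atoms: none
Why: Dess–Martin oxidation of the secondary alcohol to the C8 ketone under neutral conditions, C9 already holding its stable equatorial configuration.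

Step 11
Reactants: 20 methyl (2Z)-5-[(1S,4aS,6R,8aR)-6-[tert-butyl(dimethyl)silyl]oxy-5,5,8a-trimethyl-2-oxodecahydronaphthalen-1-yl]-3-methylpent-2-enoate
Product: 21 methyl (2Z)-5-[(1R,4aS,6R,8aS)-6-[tert-butyl(dimethyl)silyl]oxy-5,5,8a-trimethyl-2-methylidenedecahydronaphthalen-1-yl]-3-methylpent-2-enoate
Conditions: Zn, CH2Br2, TiCl4, THF/CH2Cl2, 0 °C → rt
Reagents that add atoms: dibromomethane BrCBr
Why: Lombardo methylenation, whose non-basic zinc–titanium methylene reagent should convert the hindered, enolisable ketone into the exocyclic alkene without touching the ester or the enoate geometry.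

Step 12
Reactants: 21 methyl (2Z)-5-[(1R,4aS,6R,8aS)-6-[tert-butyl(dimethyl)silyl]oxy-5,5,8a-trimethyl-2-methylidenedecahydronaphthalen-1-yl]-3-methylpent-2-enoate
Product: 23 methyl (2Z)-5-[(1R,2R,4aS,6R,8aS)-6-[tert-butyl(dimethyl)silyl]oxy-2-(hydroxymethyl)-5,5,8a-trimethyldecahydronaphthalen-1-yl]-3-methylpent-2-enoate, via B-alkyl-9-BBN adduct 22 (not isolated)
Conditions: 9-BBN, THF, rt → 50 °C; then H2O2, aq. NaOAc, 0 °C → rt
Reagents that add atoms: hydrogen peroxide OO
Why: Hydroboration–oxidation in which 9-BBN should place boron on C17 and deliver hydrogen to C8 from the equatorial direction, anti to the axial C10 methyl, so that the CH2OH group ends up axial (8R), the trisubstituted enoate being inert to this borane.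

Step 13
Reactants: 23 methyl (2Z)-5-[(1R,2R,4aS,6R,8aS)-6-[tert-butyl(dimethyl)silyl]oxy-2-(hydroxymethyl)-5,5,8a-trimethyldecahydronaphthalen-1-yl]-3-methylpent-2-enoate
Product: 24 methyl (2Z)-5-[(1R,2R,4aS,6R,8aS)-6-hydroxy-2-(hydroxymethyl)-5,5,8a-trimethyldecahydronaphthalen-1-yl]-3-methylpent-2-enoate
Conditions: HF·pyridine, THF/pyridine, rt → 40 °C
Reagents that add atoms: none
Why: Fluoride-mediated cleavage of the silyl ether frees O3 under conditions that leave the enoate alone and before the epimerisable aldehyde exists.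

Step 14
Reactants: 24 methyl (2Z)-5-[(1R,2R,4aS,6R,8aS)-6-hydroxy-2-(hydroxymethyl)-5,5,8a-trimethyldecahydronaphthalen-1-yl]-3-methylpent-2-enoate
Product: 25 methyl (2Z)-5-[(1R,2R,4aS,6R,8aS)-2-formyl-6-hydroxy-5,5,8a-trimethyldecahydronaphthalen-1-yl]-3-methylpent-2-enoate
Conditions: TEMPO (10 mol %), PhI(OAc)2, CH2Cl2, rt
Reagents that add atoms: none
Why: Oxoammonium oxidation, which should take the primary C17 alcohol to the aldehyde much faster than the hindered secondary C3 alcohol and is mild enough not to epimerise the axial C8 aldehyde.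

Compound list
1 | 2-methylcyclohex-2-en-1-one | CC1=CCCCC1=O | starting material
2 | 1-methoxy-2-methyl-1-(trimethylsilyloxy)prop-1-ene | COC(=C(C)C)O[Si](C)(C)C | starting material
3 | methyl 2-methyl-2-[(1S)-2-methyl-3-(trimethylsilyloxy)cyclohex-2-en-1-yl]propanoate | COC(=O)C(C)(C)[C@H]1CCCC(O[Si](C)(C)C)=C1C | intermediate
4 | tert-butyl acrylate | C=CC(=O)OC(C)(C)C | starting material
5 | potassium (3S)-3-(1-methoxy-2-methyl-1-oxopropan-2-yl)-2-methylcyclohex-1-en-1-olate | COC(=O)C(C)(C)[C@H]1CCCC([O-])=C1C.[K+] | intermediate (not isolated)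
6 | methyl 2-[(1S,2R)-2-(3-tert-butoxy-3-oxopropyl)-2-methyl-3-oxocyclohexyl]-2-methylpropanoate (Michael adduct, present as its potassium ester enolate) | COC(=O)C(C)(C)[C@H]1CCCC(=O)[C@]1(C)CCC(=O)OC(C)(C)C | intermediate (not isolated)
7 | tert-butyl (4aR,8aR)-4,4,8a-trimethyl-3,8-dioxodecahydronaphthalene-2-carboxylate (trans-fused; C2 epimers and enol) | O=C1CCC[C@@H]2C(C)(C)C(=O)C(C(=O)OC(C)(C)C)C[C@@]12C | intermediate
8 | dipotassium dienolate of 7 (C9 enolate and β-keto ester enolate) | [K+].[K+].[O-]C1=CCC[C@@H]2C(C)(C)C([O-])=C(C(=O)OC(C)(C)C)C[C@@]12C | intermediate (not isolated)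
9 | tert-butyl (4aS,8aR)-4,4,8a-trimethyl-3-oxo-8-(trifluoromethylsulfonyloxy)-1,2,3,4,4a,5,6,8a-octahydronaphthalene-2-carboxylate | O=S(=O)(OC1=CCC[C@@H]2C(C)(C)C(=O)C(C(=O)OC(C)(C)C)C[C@@]12C)C(F)(F)F | intermediate
10 | (4aS,8aR)-4,4,8a-trimethyl-3-oxo-8-(trifluoromethylsulfonyloxy)-1,2,3,4,4a,5,6,8a-octahydronaphthalene-2-carboxylic acid | O=S(=O)(OC1=CCC[C@@H]2C(C)(C)C(=O)C(C(=O)O)C[C@@]12C)C(F)(F)F | intermediate (not isolated)
11 | (4aS,8aR)-5,5,8a-trimethyl-6-oxo-3,4,4a,5,6,7,8,8a-octahydronaphthalen-1-yl trifluoromethanesulfonate | O=S(=O)(OC1=CCC[C@@H]2C(C)(C)C(=O)CC[C@@]12C)C(F)(F)F | intermediate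
12 | (4aR,6R,8aR)-6-hydroxy-5,5,8a-trimethyl-3,4,4a,5,6,7,8,8a-octahydronaphthalen-1-yl trifluoromethanesulfonate | O=S(=O)(OC1=CCC[C@@H]2C(C)(C)[C@H](O)CC[C@@]12C)C(F)(F)F | intermediate
13 | (4aR,6R,8aR)-6-[tert-butyl(dimethyl)silyl]oxy-5,5,8a-trimethyl-3,4,4a,5,6,7,8,8a-octahydronaphthalen-1-yl trifluoromethanesulfonate | O=S(=O)(OC1=CCC[C@@H]2C(C)(C)[C@H](O[Si](C)(C)C(C)(C)C)CC[C@@]12C)C(F)(F)F | intermediate
14 | 4-methyl-5,6-dihydro-2H-pyran-2-one | CC1=CC(=O)OCC1 | starting material
15 | methyl (2Z)-5-iodo-3-methylpent-2-enoate | COC(=O)/C=C(/C)CCI | intermediate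
16 | [(3Z)-5-methoxy-3-methyl-5-oxopent-3-en-1-yl]zinc iodide | COC(=O)/C=C(/C)CC[Zn]I | intermediate (not isolated)
17 | methyl (2Z)-5-[(4aS,6R,8aR)-6-[tert-butyl(dimethyl)silyl]oxy-5,5,8a-trimethyl-3,4,4a,5,6,7,8,8a-octahydronaphthalen-1-yl]-3-methylpent-2-enoate | COC(=O)/C=C(/C)CCC1=CCC[C@@H]2C(C)(C)[C@H](O[Si](C)(C)C(C)(C)C)CC[C@@]12C | intermediate
18 | C8 monoalkylborane from 17 (boron equatorial at C8, H9 anti to the C10 methyl) | COC(=O)/C=C(/C)CC[C@@H]1[C@@H](B)CC[C@@H]2C(C)(C)[C@H](O[Si](C)(C)C(C)(C)C)CC[C@@]12C | intermediate (not isolated)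
19 | methyl (2Z)-5-[(1S,2S,4aS,6R,8aR)-6-[tert-butyl(dimethyl)silyl]oxy-2-hydroxy-5,5,8a-trimethyldecahydronaphthalen-1-yl]-3-methylpent-2-enoate | COC(=O)/C=C(/C)CC[C@@H]1[C@@H](O)CC[C@@H]2C(C)(C)[C@H](O[Si](C)(C)C(C)(C)C)CC[C@@]12C | intermediate
20 | methyl (2Z)-5-[(1S,4aS,6R,8aR)-6-[tert-butyl(dimethyl)silyl]oxy-5,5,8a-trimethyl-2-oxodecahydronaphthalen-1-yl]-3-methylpent-2-enoate | COC(=O)/C=C(/C)CC[C@@H]1C(=O)CC[C@@H]2C(C)(C)[C@H](O[Si](C)(C)C(C)(C)C)CC[C@@]12C | intermediate
21 | methyl (2Z)-5-[(1R,4aS,6R,8aS)-6-[tert-butyl(dimethyl)silyl]oxy-5,5,8a-trimethyl-2-methylidenedecahydronaphthalen-1-yl]-3-methylpent-2-enoate | COC(=O)/C=C(/C)CC[C@@H]1C(=C)CC[C@@H]2C(C)(C)[C@H](O[Si](C)(C)C(C)(C)C)CC[C@@]12C | intermediate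
22 | B-alkyl-9-borabicyclo[3.3.1]nonane from 21 (boron on C17, C17 axial) | COC(=O)/C=C(/C)CC[C@@H]1[C@H](CB3C4CCCC3CCC4)CC[C@@H]2C(C)(C)[C@H](O[Si](C)(C)C(C)(C)C)CC[C@@]12C | intermediate (not isolated)
23 | methyl (2Z)-5-[(1R,2R,4aS,6R,8aS)-6-[tert-butyl(dimethyl)silyl]oxy-2-(hydroxymethyl)-5,5,8a-trimethyldecahydronaphthalen-1-yl]-3-methylpent-2-enoate | COC(=O)/C=C(/C)CC[C@@H]1[C@H](CO)CC[C@@H]2C(C)(C)[C@H](O[Si](C)(C)C(C)(C)C)CC[C@@]12C | intermediate
24 | methyl (2Z)-5-[(1R,2R,4aS,6R,8aS)-6-hydroxy-2-(hydroxymethyl)-5,5,8a-trimethyldecahydronaphthalen-1-yl]-3-methylpent-2-enoate | COC(=O)/C=C(/C)CC[C@@H]1[C@H](CO)CC[C@@H]2C(C)(C)[C@H](O)CC[C@@]12C | intermediate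
25 | methyl (2Z)-5-[(1R,2R,4aS,6R,8aS)-2-formyl-6-hydroxy-5,5,8a-trimethyldecahydronaphthalen-1-yl]-3-methylpent-2-enoate (3R,5S,8R,9R,10S in labdane numbering) | COC(=O)/C=C(/C)CC[C@@H]1[C@H](C=O)CC[C@@H]2C(C)(C)[C@H](O)CC[C@@]12C | target

Total step count: 14. Longest linear sequence: 13 steps (steps 1–6 and 8–14); step 7 is a one-step branch.

Steps most likely to fail

Step 1. The α-methyl group may change how the enone binds the catalyst, so enantiofacial control and rate may drop. Fallback: the catalytic addition of 2 is run with (S)-diphenylprolinol-derived B-(o-tolyl)oxazaborolidine·HNTf2 on cyclohex-2-en-1-one F1, the substrate class on which it is established, to give methyl 2-methyl-2-[(1S)-3-(trimethylsilyloxy)cyclohex-2-en-1-yl]propanoate F2. KOt-Bu then MeI in THF methylates C10 to methyl 2-methyl-2-[(1S)-2-methyl-3-oxocyclohexyl]propanoate F3 (C10 configuration of no consequence). Thermodynamic silylation (Me3SiCl, NaI, Et3N, MeCN) then gives the more substituted enol ether. This fallback sets out from 2 and returns at 3.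

Step 2. The Michael addition of the hindered tetrasubstituted enolate may reverse, or the acrylate may oligomerise, before the Dieckmann closure takes place. Fallback: enolate 5 (made from 3 as in step 2) is alkylated with allyl bromide, anti to the C5 substituent, to methyl 2-methyl-2-[(1S,2R)-2-methyl-3-oxo-2-(prop-2-en-1-yl)cyclohexyl]propanoate F4. 9-BBN then H2O2/NaOAc gives methyl 2-[(1S,2R)-2-(3-hydroxypropyl)-2-methyl-3-oxocyclohexyl]-2-methylpropanoate F5. TEMPO/NaOCl then NaClO2 gives 3-[(1R,2S)-2-(1-methoxy-2-methyl-1-oxopropan-2-yl)-1-methyl-6-oxocyclohexyl]propanoic acid F6. tert-Butyl 2,2,2-trichloroacetimidate with catalytic BF3·OEt2 gives the keto diester, now isolated, which KOt-Bu in THF closes to 7. This fallback sets out from 3 and returns at 6.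

Step 9. Borane may reduce or hydroborate the conjugated ester while addition to the hindered C8=C9 bond is slow. Fallback: 17 is epoxidised with mCPBA (CH2Cl2, 0 °C) on the face anti to the C10 methyl to the 8,9-epoxide of 17 F7, the enoate being too electron-poor to react. BF3·OEt2 (CH2Cl2, −78 °C) then isomerises the epoxide by 1,2-hydride shift from C8 to C9 (Meinwald rearrangement), and brief equilibration on basic alumina puts the side chain equatorial. This fallback sets out from 17 and returns at 20.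

Further compounds
F1 | step 1 | cyclohex-2-en-1-one | O=C1C=CCCC1
F2 | step 1 | methyl 2-methyl-2-[(1S)-3-(trimethylsilyloxy)cyclohex-2-en-1-yl]propanoate | COC(=O)C(C)(C)[C@H]1CCCC(O[Si](C)(C)C)=C1
F3 | step 1 | methyl 2-methyl-2-[(1S)-2-methyl-3-oxocyclohexyl]propanoate (C2 epimers) | COC(=O)C(C)(C)[C@H]1CCCC(=O)C1C
F4 | step 2 | methyl 2-methyl-2-[(1S,2R)-2-methyl-3-oxo-2-(prop-2-en-1-yl)cyclohexyl]propanoate | COC(=O)C(C)(C)[C@H]1CCCC(=O)[C@]1(C)CC=C
F5 | step 2 | methyl 2-[(1S,2R)-2-(3-hydroxypropyl)-2-methyl-3-oxocyclohexyl]-2-methylpropanoate | COC(=O)C(C)(C)[C@H]1CCCC(=O)[C@]1(C)CCCO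
F6 | step 2 | 3-[(1R,2S)-2-(1-methoxy-2-methyl-1-oxopropan-2-yl)-1-methyl-6-oxocyclohexyl]propanoic acid | COC(=O)C(C)(C)[C@H]1CCCC(=O)[C@]1(C)CCC(=O)O
F7 | step 9 | 8,9-epoxide of 17 (oxygen anti to the C10 methyl) | COC(=O)/C=C(/C)CC[C@]1(O2)[C@@H]2CC[C@@H]3C(C)(C)[C@H](O[Si](C)(C)C(C)(C)C)CC[C@@]13C
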